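**Retrosynthetic overview**
- Target ⇐ thiolate mono-O-demethylation of a ring A dimethyl ether whose two methoxy groups are equivalent, preceded by hydrogenolysis of four benzyl ethers.
- Ring A is kept mirror-symmetric (3,5-dimethoxy) so its two 4-(benzyloxy)benzyl groups go in one at a time (NBS bromination, then Negishi benzylation, twice), each through a single regiodefined intermediate.
- Bibenzyl ⇐ hydroboration/B-alkyl Suzuki–Miyaura coupling of commercial 3,5-dimethoxystyrene with a ring B aryl bromide, made directly at the alkane level (no stilbene, no Wittig).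
- Ring B bromide ⇐ iodide-selective Negishi benzylation of O-benzylated 5-bromo-2-iodophenol with the same benzylzinc reagent.
- No ring is constructed: ring B is joined to its outer ring first, then to ring A, and the last two outer rings are attached to ring A.

Assumption: the target SMILES has no stereocentre and no stereogenic double bond, so the compound is achiral and no enantiocontrol is needed.
Assumption: zinc reagent 4 is prepared in one batch large enough for steps 3, 6 and 8.

**Route**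

Step 1
Reactants: 1 5-bromo-2-iodophenol
Product: 2 2-(benzyloxy)-4-bromo-1-iodobenzene
Conditions: BnBr (1.1 equiv), K2CO3, DMF, 25 °C
Reagents that add atoms: benzyl bromide, BrCc1ccccc1
Why: Williamson ether synthesis on the only nucleophilic site; both carbon–halogen bonds are inert to carbonate at room temperature.

Step 2
Reactants: 3 4-(benzyloxy)benzyl chloride
Product: 4 [4-(benzyloxy)benzyl]zinc chloride as its LiCl adduct in THF (titrated and used as solution)
Conditions: Zn dust (1.5 equiv, pre-activated), LiCl (1.5 equiv), THF, 25 °C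
Reagents that add atoms: zinc, [Zn]
Why: LiCl-promoted direct oxidative insertion of zinc into a benzylic carbon–chlorine bond gives the benzylic zinc chloride with little Wurtz dimer and leaves the aryl benzyl ether untouched.

Step 3
Reactants: 2 2-(benzyloxy)-4-bromo-1-iodobenzene; 4 [4-(benzyloxy)benzyl]zinc chloride
Product: 5 2-(benzyloxy)-1-[4-(benzyloxy)benzyl]-4-bromobenzene
Conditions: 4 (1.1 equiv), Pd(PPh3)4 (3 mol %), THF, 0 → 25 °C
Reagents that add atoms: none
Why: Negishi cross-coupling in which zerovalent palladium inserts into the carbon–iodine bond at room temperature while the carbon–bromine bond stays intact, so the ring B diarylmethane forms with the bromine kept for the next coupling.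

Step 4
Reactants: 6 3,5-dimethoxystyrene; 7 9-borabicyclo[3.3.1]nonane (9-BBN); 5 2-(benzyloxy)-1-[4-(benzyloxy)benzyl]-4-bromobenzene
Product: 9 1-{2-[3-(benzyloxy)-4-[4-(benzyloxy)benzyl]phenyl]ethyl}-3,5-dimethoxybenzene, via alkylborane 8 (not isolated)
Conditions: 9-BBN (0.5 M in THF, 1.1 equiv), THF, 0 → 25 °C; then 5 (0.95 equiv), Pd(dppf)Cl2·CH2Cl2 (3 mol %), aq K3PO4, DMF, 65 °C
Reagents that add atoms: none
Why: Anti-Markovnikov hydroboration followed by B-alkyl Suzuki–Miyaura coupling with an unhindered aryl bromide gives the bibenzyl directly at the alkane oxidation level.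

Step 5
Reactants: 9 1-{2-[3-(benzyloxy)-4-[4-(benzyloxy)benzyl]phenyl]ethyl}-3,5-dimethoxybenzene
Product: 10 1-{2-[3-(benzyloxy)-4-[4-(benzyloxy)benzyl]phenyl]ethyl}-2-bromo-3,5-dimethoxybenzene
Conditions: NBS (1.00 equiv), MeCN/CH2Cl2 (3:1), −20 → 0 °C, dark
Reagents that add atoms: N-bromosuccinimide, O=C1CCC(=O)N1Br
Why: Electrophilic aromatic bromination; ring A is a 5-alkylresorcinol diether far more nucleophilic than the mono-alkoxy rings, its two positions para to a methoxy group and ortho to the chain are equivalent by symmetry, and the position between the two methoxy groups reacts last, so one equivalent gives a single monobromide.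

Step 6
Reactants: 10 1-{2-[3-(benzyloxy)-4-[4-(benzyloxy)benzyl]phenyl]ethyl}-2-bromo-3,5-dimethoxybenzene; 4 [4-(benzyloxy)benzyl]zinc chloride
Product: 11 2-[4-(benzyloxy)benzyl]-1-{2-[3-(benzyloxy)-4-[4-(benzyloxy)benzyl]phenyl]ethyl}-3,5-dimethoxybenzene
Conditions: 4 (1.5 equiv), Pd(OAc)2 (3 mol %), SPhos (6 mol %), THF, 25 → 60 °C
Reagents that add atoms: none
Why: Negishi cross-coupling; the bulky electron-rich biarylphosphine lets palladium insert into the electron-rich, doubly ortho-flanked carbon–bromine bond, and the benzylic zinc reagent transmetalates fast and has no β-hydrogen.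

Step 7
Reactants: 11 2-[4-(benzyloxy)benzyl]-1-{2-[3-(benzyloxy)-4-[4-(benzyloxy)benzyl]phenyl]ethyl}-3,5-dimethoxybenzene
Product: 12 2-[4-(benzyloxy)benzyl]-1-{2-[3-(benzyloxy)-4-[4-(benzyloxy)benzyl]phenyl]ethyl}-6-bromo-3,5-dimethoxybenzene
Conditions: NBS (1.00 equiv), MeCN/CH2Cl2 (3:1), −20 → 0 °C, dark
Reagents that add atoms: N-bromosuccinimide, O=C1CCC(=O)N1Br
Why: Electrophilic aromatic bromination of the still most electron-rich ring A at its remaining position para to a methoxy group and ortho to the chain, which is preferred over the crowded position between the two methoxy groups and over the mono-alkoxy rings.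

Step 8
Reactants: 12 2-[4-(benzyloxy)benzyl]-1-{2-[3-(benzyloxy)-4-[4-(benzyloxy)benzyl]phenyl]ethyl}-6-bromo-3,5-dimethoxybenzene; 4 [4-(benzyloxy)benzyl]zinc chloride
Product: 13 2,6-bis[4-(benzyloxy)benzyl]-1-{2-[3-(benzyloxy)-4-[4-(benzyloxy)benzyl]phenyl]ethyl}-3,5-dimethoxybenzene
Conditions: 4 (2.0 equiv), Pd(OAc)2 (5 mol %), SPhos (10 mol %), THF, 65 °C
Reagents that add atoms: none
Why: Second Negishi cross-coupling under the same hindered-bromide catalyst system completes the mirror-symmetric, fully substituted ring A.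

Step 9
Reactants: 13 2,6-bis[4-(benzyloxy)benzyl]-1-{2-[3-(benzyloxy)-4-[4-(benzyloxy)benzyl]phenyl]ethyl}-3,5-dimethoxybenzene
Product: 14 5-{2-[2,6-bis(4-hydroxybenzyl)-3,5-dimethoxyphenyl]ethyl}-2-(4-hydroxybenzyl)phenol
Conditions: H2 (1 atm), 10% Pd/C, THF/MeOH (1:1), 25 °C
Reagents that add atoms: none
Why: Catalytic hydrogenolysis cleaves the four benzyl aryl ethers to toluene while the methyl ethers and the diarylmethane and bibenzyl C–C bonds are inert.

Step 10
Reactants: 14 5-{2-[2,6-bis(4-hydroxybenzyl)-3,5-dimethoxyphenyl]ethyl}-2-(4-hydroxybenzyl)phenol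
Product: 15 2,4-bis(4-hydroxybenzyl)-3-{2-[3-hydroxy-4-(4-hydroxybenzyl)phenyl]ethyl}-5-methoxyphenol (CNP0207338.0)
Conditions: EtSNa (8 equiv), DMF, 130 °C, argon; then 1 M HCl
Reagents that add atoms: none
Why: Thiolate SN2 O-demethylation in which the two methoxy groups are mirror-related so either gives the same product, and the ring A phenoxide formed makes the second aryloxide a far poorer leaving group, which stops the reaction at the achiral monomethyl ether.

**Compound list**
1 | 5-bromo-2-iodophenol | Oc1cc(Br)ccc1I | starting material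
2 | 2-(benzyloxy)-4-bromo-1-iodobenzene | Brc1ccc(I)c(OCc2ccccc2)c1 | intermediate
3 | 4-(benzyloxy)benzyl chloride | ClCc1ccc(OCc2ccccc2)cc1 | starting material
4 | [4-(benzyloxy)benzyl]zinc chloride (LiCl adduct, THF solution) | Cl[Zn]Cc1ccc(OCc2ccccc2)cc1 | intermediate
5 | 2-(benzyloxy)-1-[4-(benzyloxy)benzyl]-4-bromobenzene | Brc1ccc(Cc2ccc(OCc3ccccc3)cc2)c(OCc2ccccc2)c1 | intermediate
6 | 3,5-dimethoxystyrene | C=Cc1cc(OC)cc(OC)c1 | starting material
7 | 9-borabicyclo[3.3.1]nonane (9-BBN) | B1C2CCCC1CCC2 | starting material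
8 | 9-[2-(3,5-dimethoxyphenyl)ethyl]-9-borabicyclo[3.3.1]nonane (not isolated) | COc1cc(OC)cc(CCB2C3CCCC2CCC3)c1 | intermediate
9 | 1-{2-[3-(benzyloxy)-4-[4-(benzyloxy)benzyl]phenyl]ethyl}-3,5-dimethoxybenzene | COc1cc(OC)cc(CCc2ccc(Cc3ccc(OCc4ccccc4)cc3)c(OCc3ccccc3)c2)c1 | intermediate
10 | 1-{2-[3-(benzyloxy)-4-[4-(benzyloxy)benzyl]phenyl]ethyl}-2-bromo-3,5-dimethoxybenzene | COc1cc(OC)c(Br)c(CCc2ccc(Cc3ccc(OCc4ccccc4)cc3)c(OCc3ccccc3)c2)c1 | intermediate
11 | 2-[4-(benzyloxy)benzyl]-1-{2-[3-(benzyloxy)-4-[4-(benzyloxy)benzyl]phenyl]ethyl}-3,5-dimethoxybenzene | COc1cc(OC)c(Cc2ccc(OCc3ccccc3)cc2)c(CCc2ccc(Cc3ccc(OCc4ccccc4)cc3)c(OCc3ccccc3)c2)c1 | intermediate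
12 | 2-[4-(benzyloxy)benzyl]-1-{2-[3-(benzyloxy)-4-[4-(benzyloxy)benzyl]phenyl]ethyl}-6-bromo-3,5-dimethoxybenzene | COc1cc(OC)c(Cc2ccc(OCc3ccccc3)cc2)c(CCc2ccc(Cc3ccc(OCc4ccccc4)cc3)c(OCc3ccccc3)c2)c1Br | intermediate
13 | 2,6-bis[4-(benzyloxy)benzyl]-1-{2-[3-(benzyloxy)-4-[4-(benzyloxy)benzyl]phenyl]ethyl}-3,5-dimethoxybenzene | COc1cc(OC)c(Cc2ccc(OCc3ccccc3)cc2)c(CCc2ccc(Cc3ccc(OCc4ccccc4)cc3)c(OCc3ccccc3)c2)c1Cc1ccc(OCc2ccccc2)cc1 | intermediate
14 | 5-{2-[2,6-bis(4-hydroxybenzyl)-3,5-dimethoxyphenyl]ethyl}-2-(4-hydroxybenzyl)phenol | COc1cc(OC)c(Cc2ccc(O)cc2)c(CCc2ccc(Cc3ccc(O)cc3)c(O)c2)c1Cc1ccc(O)cc1 | intermediate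
15 | 2,4-bis(4-hydroxybenzyl)-3-{2-[3-hydroxy-4-(4-hydroxybenzyl)phenyl]ethyl}-5-methoxyphenol (CNP0207338.0, achiral) | COc1cc(O)c(Cc2ccc(O)cc2)c(CCc2ccc(Cc3ccc(O)cc3)c(O)c2)c1Cc1ccc(O)cc1 | target

**Step count and risk**

Total step count: 10. Longest linear sequence: 9 steps (1 → 3 → 4 → 5 → 6 → 7 → 8 → 9 → 10); step 2 is a one-step side branch.

The three steps most likely to fail:

Step 10 (mono-demethylation of a tetraphenol). Over-demethylation to the resorcinol, or a sluggish reaction of the polyphenoxide, would cost material at the last step. The fallback gives up the symmetric ring A and carries the methyl/benzyl difference from the start; it sets out from aryl bromide 5, with 4 and 7 as partners, and comes back at target 15. Commercial 3-bromo-5-methoxyphenol is benzylated (BnBr, K2CO3, DMF) to 1-(benzyloxy)-3-bromo-5-methoxybenzene F1. Vinylation (potassium vinyltrifluoroborate, Pd(dppf)Cl2·CH2Cl2, K2CO3, 1,4-dioxane/H2O, 85 °C) gives 1-(benzyloxy)-3-methoxy-5-vinylbenzene F2. Hydroboration with 7 gives the alkylborane F3, which couples with 5 under the conditions of step 4 to the unsymmetrical bibenzyl F4. 1,3-Dibromo-5,5-dimethylhydantoin (1.0 equiv, MeCN/CH2Cl2, 0 °C) brominates both ring A positions ortho to the chain and gives the dibromide F5; both are coupled in the same flask, so it does not matter that they cannot be told apart. Twofold Negishi coupling with 4 (3 equiv, Pd(OAc)2, SPhos, THF, 60 °C) gives the pentabenzyl ether F6. Hydrogenolysis (H2, 10% Pd/C, THF/MeOH) then cleaves all five benzyl ethers and gives 15 without any demethylation.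

Step 8 (Negishi coupling at the most hindered bromide). The bromide sits between a methoxy group and the chain on a fully substituted ring, so oxidative addition may be slow and protodebromination may compete. The fallback replaces cross-coupling by carbonyl addition; it sets out from bromide 12 and comes back at 13. Lithium–bromine exchange (t-BuLi, 2.1 equiv, THF, −78 °C) gives the aryllithium F7. Addition to 4-(benzyloxy)benzaldehyde gives the racemic diarylmethanol F8. Ionic hydrogenation (Et3SiH, CF3CO2H, CH2Cl2, −20 °C) of this doubly activated carbinol removes the hydroxyl and its transient stereocentre and gives 13.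

Step 7 (site-selective second bromination). Bromination could stray to the position between the methoxy groups or to one of the four mono-alkoxy rings. The fallback uses a carbon electrophile that reacts only with the dialkoxy ring; it sets out from 11 and comes back at 13, bypassing 12 and step 8. Vilsmeier–Haack formylation (POCl3, DMF, 0 → 60 °C; aq NaOAc) gives the aldehyde F9. Condensation with TsNHNH2 (MeOH, 50 °C) gives the N-tosylhydrazone F10. Metal-free reductive coupling of F10 with 4-(benzyloxy)phenylboronic acid (K2CO3, 1,4-dioxane, 110 °C) forms the diarylmethane and gives 13.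

**Further compounds**
F1 | step 10 | 1-(benzyloxy)-3-bromo-5-methoxybenzene | COc1cc(OCc2ccccc2)cc(Br)c1
F2 | step 10 | 1-(benzyloxy)-3-methoxy-5-vinylbenzene | COc1cc(OCc2ccccc2)cc(C=C)c1
F3 | step 10 | 9-{2-[3-(benzyloxy)-5-methoxyphenyl]ethyl}-9-borabicyclo[3.3.1]nonane | COc1cc(OCc2ccccc2)cc(CCB2C3CCCC2CCC3)c1
F4 | step 10 | 1-(benzyloxy)-3-{2-[3-(benzyloxy)-4-[4-(benzyloxy)benzyl]phenyl]ethyl}-5-methoxybenzene | COc1cc(OCc2ccccc2)cc(CCc2ccc(Cc3ccc(OCc4ccccc4)cc3)c(OCc3ccccc3)c2)c1
F5 | step 10 | 1-(benzyloxy)-2,4-dibromo-3-{2-[3-(benzyloxy)-4-[4-(benzyloxy)benzyl]phenyl]ethyl}-5-methoxybenzene | COc1cc(OCc2ccccc2)c(Br)c(CCc2ccc(Cc3ccc(OCc4ccccc4)cc3)c(OCc3ccccc3)c2)c1Br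
F6 | step 10 | 1-(benzyloxy)-2,4-bis[4-(benzyloxy)benzyl]-3-{2-[3-(benzyloxy)-4-[4-(benzyloxy)benzyl]phenyl]ethyl}-5-methoxybenzene | COc1cc(OCc2ccccc2)c(Cc2ccc(OCc3ccccc3)cc2)c(CCc2ccc(Cc3ccc(OCc4ccccc4)cc3)c(OCc3ccccc3)c2)c1Cc1ccc(OCc2ccccc2)cc1
F7 | step 8 | aryllithium: compound 12 with lithium in place of bromine | COc1cc(OC)c(Cc2ccc(OCc3ccccc3)cc2)c(CCc2ccc(Cc3ccc(OCc4ccccc4)cc3)c(OCc3ccccc3)c2)c1[Li]
F8 | step 8 | diarylmethanol: compound 13 carrying CH(OH) in place of the CH2 of the last benzyl group (racemic, stereocentre undefined) | COc1cc(OC)c(Cc2ccc(OCc3ccccc3)cc2)c(CCc2ccc(Cc3ccc(OCc4ccccc4)cc3)c(OCc3ccccc3)c2)c1C(O)c1ccc(OCc2ccccc2)cc1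
F9 | step 7 | 3-[4-(benzyloxy)benzyl]-2-{2-[3-(benzyloxy)-4-[4-(benzyloxy)benzyl]phenyl]ethyl}-4,6-dimethoxybenzaldehyde | COc1cc(OC)c(Cc2ccc(OCc3ccccc3)cc2)c(CCc2ccc(Cc3ccc(OCc4ccccc4)cc3)c(OCc3ccccc3)c2)c1C=O
F10 | step 7 | (E)-N-tosylhydrazone of aldehyde F9 | COc1cc(OC)c(Cc2ccc(OCc3ccccc3)cc2)c(CCc2ccc(Cc3ccc(OCc4ccccc4)cc3)c(OCc3ccccc3)c2)c1/C=N/NS(=O)(=O)c1ccc(C)cc1
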